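**Plan**

- Target: 5,2',4'-trihydroxy-7-methoxy-5'-prenylisoflavone. It is achiral, so no stereocentre has to be set.
- Retrosynthesis: the three phenols are masked as MOM ethers, then C2 is removed (O1–C2 and C2–C3) to leave a 2-hydroxydeoxybenzoin and DMF dimethyl acetal.
- The deoxybenzoin is cut at O1–C8a and C4–C4a together. C8a and C4a are neighbouring carbons of ring A that carry O1 and the C4 acyl carbon, and the C5 oxygen flanks C4a. This is the pattern a 3-alkoxyaryne leaves after inserting into a carboxylic acid C–O bond.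
- Forward: the ring A silylaryl triflate is made from 5-methoxyresorcinol (4 steps) and the ring B arylacetic acid from 4,6-dibromoresorcinol (4 steps). They are joined by aryne insertion, ring C is closed last with DMF dimethyl acetal, and the MOM groups are then removed.
- Stereochemistry: none in the target. The only stereo element on the way is the alkene geometry of a transient enaminone, which is lost on ring closure.

Key step: step 9

Remark: the enaminone formed during ring closure is drawn without alkene geometry, because either isomer should close to the same chromone.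

**Route**

Step 1
Reactants: 1 5-methoxyresorcinol
Product: 2 3-methoxy-5-(methoxymethoxy)phenol
Conditions: NaH (1.0 equiv), MOMCl (1.0 equiv), DMF, 0 °C to rt; chromatographic separation, diol and bis-ether recycled
Reagents that add atoms: chloromethyl methyl ether (MOMCl), COCCl
Why: Williamson-type O-alkylation of the monosodium phenoxide should give the mono-acetal as the main component of a statistical mixture, from which unreacted 1 and the bis-ether are separable.

Step 2
Reactants: 2 3-methoxy-5-(methoxymethoxy)phenol
Product: 3 3-methoxy-5-(methoxymethoxy)phenyl N-isopropylcarbamate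
Conditions: iPrNCO (1.2 equiv), Et3N (0.2 equiv), CH2Cl2, rt
Reagents that add atoms: isopropyl isocyanate, CC(C)N=C=O
Why: Amine-catalysed addition of the phenol to the isocyanate (carbamoylation) should be clean because the free phenol is the only nucleophile present.

Step 3
Reactants: 3 3-methoxy-5-(methoxymethoxy)phenyl N-isopropylcarbamate
Product: 7 5-methoxy-3-(methoxymethoxy)-2-(trimethylsilyl)phenyl N-isopropylcarbamate, via N-silyl carbamate 4 (not isolated), via ortho-lithiated carbamate 5 (not isolated), via N,C-disilyl carbamate 6 (not isolated)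
Conditions: TBSOTf (1.05 equiv), TMEDA (1.1 equiv), Et2O, 0 °C to rt; n-BuLi (2 equiv), TMEDA (2 equiv), −78 °C; TMSCl (3 equiv), −78 °C to rt; aq NaHSO4, 0 °C (N–Si hydrolysis)
Reagents that add atoms: chlorotrimethylsilane (TMSCl), C[Si](C)(C)Cl
Why: Directed ortho-metalation with transient N-silylation, in which the silylated carbamate (the strongest director) and the chelating OMOM group should cooperate to steer lithiation to the carbon between them rather than to the positions flanked by the weaker OMe director, the aryllithium being silylated at −78 °C before any anionic Fries shift.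

Step 4
Reactants: 7 5-methoxy-3-(methoxymethoxy)-2-(trimethylsilyl)phenyl N-isopropylcarbamate
Product: 9 5-methoxy-3-(methoxymethoxy)-2-(trimethylsilyl)phenyl trifluoromethanesulfonate, via silylphenol 8 (not isolated)
Conditions: Et2NH (1.5 equiv), DBU (1.5 equiv), MeCN, 40 °C; then PhNTf2 (1.5 equiv), rt
Reagents that add atoms: N-phenylbis(trifluoromethanesulfonimide) (PhNTf2), O=S(=O)(N(c1ccccc1)S(=O)(=O)C(F)(F)F)C(F)(F)F
Why: E1cB cleavage of the N-monosubstituted carbamate by DBU (the expelled isocyanate is trapped by Et2NH) frees the phenoxide under basic conditions that spare the acetal and the C–Si bond, and in situ sulfonylation with PhNTf2 should give the ortho-silylaryl triflate.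

Step 5
Reactants: 10 4,6-dibromoresorcinol
Product: 11 1,5-dibromo-2,4-bis(methoxymethoxy)benzene
Conditions: NaH (2.5 equiv), MOMCl (2.5 equiv), DMF, 0 °C to rt
Reagents that add atoms: chloromethyl methyl ether (MOMCl), COCCl
Why: Twofold Williamson-type O-alkylation of the bis-phenoxide, which the ortho bromines should not hinder.

Step 6
Reactants: 11 1,5-dibromo-2,4-bis(methoxymethoxy)benzene; 12 1-bromo-3-methylbut-2-ene
Product: 14 1-bromo-2,4-bis(methoxymethoxy)-5-(3-methylbut-2-enyl)benzene, via monolithiated arene 13 (not isolated)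
Conditions: n-BuLi (1.0 equiv), THF, −78 °C; CuBr·SMe2 (1.0 equiv), −78 °C; 12 (1.5 equiv), −78 °C to rt
Reagents that add atoms: 1-bromo-3-methylbut-2-ene (12), CC(C)=CCBr
Why: Bromine–lithium exchange should stop after one bromine because the first aryllithium deactivates the ring toward a second exchange, and copper-mediated SN2 allylation of the arylmetal with prenyl bromide should deliver the linear prenyl group.

Step 7
Reactants: 14 1-bromo-2,4-bis(methoxymethoxy)-5-(3-methylbut-2-enyl)benzene; 15 ethyl bromoacetate
Product: 17 ethyl 2-[2,4-bis(methoxymethoxy)-5-(3-methylbut-2-enyl)phenyl]acetate, via Reformatsky reagent 16 (not isolated)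
Conditions: 15 (1.5 equiv), Zn dust (TMSCl-activated, 2 equiv), THF, 40 °C; then 14, Pd2(dba)3 (2 mol %), XPhos (8 mol %), THF, 65 °C
Reagents that add atoms: ethyl bromoacetate (15), CCOC(=O)CBr
Why: Negishi-type cross-coupling of the Reformatsky reagent BrZnCH2CO2Et with the aryl bromide under zerovalent palladium and a bulky biarylphosphine should forge the aryl–CH2 bond under neutral conditions that avoid Claisen condensation and tolerate the acetals and the alkene.

Step 8
Reactants: 17 ethyl 2-[2,4-bis(methoxymethoxy)-5-(3-methylbut-2-enyl)phenyl]acetate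
Product: 18 2-[2,4-bis(methoxymethoxy)-5-(3-methylbut-2-enyl)phenyl]acetic acid
Conditions: LiOH·H2O (3 equiv), THF/H2O, rt; then 1 M HCl to pH 4, 0 °C
Reagents that add atoms: lithium hydroxide, [Li+].[OH-]
Why: Saponification of the unhindered ethyl ester, with acidification only to pH 4 in the cold so that the aryl MOM acetals should survive.

Step 9
Reactants: 9 5-methoxy-3-(methoxymethoxy)-2-(trimethylsilyl)phenyl trifluoromethanesulfonate; 18 2-[2,4-bis(methoxymethoxy)-5-(3-methylbut-2-enyl)phenyl]acetic acid
Product: 21 2-[2,4-bis(methoxymethoxy)-5-(3-methylbut-2-enyl)phenyl]-1-[2-hydroxy-4-methoxy-6-(methoxymethoxy)phenyl]ethanone, via aryne 19 (not isolated), via aryl-caesium ester 20 (not isolated)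
Conditions: 18 (1.0 equiv), 9 (1.5 equiv), CsF (4 equiv), THF (0.02 M), 125 °C, sealed tube; then aq NH4Cl
Reagents that add atoms: none
Why: Fluoride attack on silicon and loss of triflate release aryne 19, to which the caesium carboxylate of 18 adds through oxygen at the aryne carbon remote from the OMOM group, leaving the aryl anion 20 on the carbon flanked by that group. The anion then attacks its own ester carbonyl (4-exo-trig) and the resulting benzoxetene alkoxide opens by C–O cleavage to the ortho-acylphenoxide, so the aryne has inserted into the acid C–O bond and O1–C8a and C4–C4a form in one operation. The closest known reaction type is the fluoride-induced insertion of arynes into carboxylic acid C–O bonds that gives ortho-hydroxyaryl ketones, an intermolecular relative of the anionic Fries shift. No ring survives the step, since the four-membered ring is only transient, and no stereocentre is created. The regioselectivity needed (oxygen meta and acyl ortho to the C5 oxygen) is secured by the inductive effect of the flanking OMOM group, which polarises the aryne and stabilises the adjacent anion. The chemoselectivity needed (acyl shift faster than protonation of 20, carboxylate addition faster than an ene reaction with the prenyl alkene or arylation of the product phenoxide) is served by the anionic nucleophile, the hot aprotic dilute medium and the limited excess of 9.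

Step 10
Reactants: 21 2-[2,4-bis(methoxymethoxy)-5-(3-methylbut-2-enyl)phenyl]-1-[2-hydroxy-4-methoxy-6-(methoxymethoxy)phenyl]ethanone; 22 N,N-dimethylformamide dimethyl acetal
Product: 24 3-[2,4-bis(methoxymethoxy)-5-(3-methylbut-2-enyl)phenyl]-7-methoxy-5-(methoxymethoxy)chromen-4-one, via enaminone 23 (not isolated)
Conditions: 22 (3 equiv), toluene, 95 °C
Reagents that add atoms: N,N-dimethylformamide dimethyl acetal (22), COC(OC)N(C)C
Why: Condensation of the amide acetal with the doubly activated methylene gives an enaminone whose β-carbon is attacked by the free ortho phenol (6-endo-trig oxa-Michael addition) with loss of dimethylamine, the standard deoxybenzoin-to-isoflavone annulation that should close ring C.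

Step 11
Reactants: 24 3-[2,4-bis(methoxymethoxy)-5-(3-methylbut-2-enyl)phenyl]-7-methoxy-5-(methoxymethoxy)chromen-4-one
Product: 25 Isopoegin B, 3-[2,4-dihydroxy-5-(3-methylbut-2-enyl)phenyl]-5-hydroxy-7-methoxychromen-4-one
Conditions: 3 M aq HCl/MeOH (1:5), 50 °C
Reagents that add atoms: none
Why: Acid-catalysed methanolysis of the three aryl MOM acetals (acetal solvolysis), with dilute acid and moderate temperature chosen so that the prenyl alkene next to the liberated 4'-hydroxyl should not be protonated.

**Compound list**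

1 | 5-methoxyresorcinol | COc1cc(O)cc(O)c1 | starting material
2 | 3-methoxy-5-(methoxymethoxy)phenol | COCOc1cc(O)cc(OC)c1 | intermediate
3 | 3-methoxy-5-(methoxymethoxy)phenyl N-isopropylcarbamate | COCOc1cc(OC)cc(OC(=O)NC(C)C)c1 | intermediate
4 | 3-methoxy-5-(methoxymethoxy)phenyl N-(tert-butyldimethylsilyl)-N-isopropylcarbamate (formed in the flask) | COCOc1cc(OC)cc(OC(=O)N(C(C)C)[Si](C)(C)C(C)(C)C)c1 | intermediate
5 | 2-lithio-5-methoxy-3-(methoxymethoxy)phenyl N-(tert-butyldimethylsilyl)-N-isopropylcarbamate (formed in the flask) | COCOc1cc(OC)cc(OC(=O)N(C(C)C)[Si](C)(C)C(C)(C)C)c1[Li] | intermediate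
6 | 5-methoxy-3-(methoxymethoxy)-2-(trimethylsilyl)phenyl N-(tert-butyldimethylsilyl)-N-isopropylcarbamate (formed in the flask) | COCOc1cc(OC)cc(OC(=O)N(C(C)C)[Si](C)(C)C(C)(C)C)c1[Si](C)(C)C | intermediate
7 | 5-methoxy-3-(methoxymethoxy)-2-(trimethylsilyl)phenyl N-isopropylcarbamate | COCOc1cc(OC)cc(OC(=O)NC(C)C)c1[Si](C)(C)C | intermediate
8 | 5-methoxy-3-(methoxymethoxy)-2-(trimethylsilyl)phenol (formed in the flask as its DBU salt) | COCOc1cc(OC)cc(O)c1[Si](C)(C)C | intermediate
9 | 5-methoxy-3-(methoxymethoxy)-2-(trimethylsilyl)phenyl trifluoromethanesulfonate | COCOc1cc(OC)cc(OS(=O)(=O)C(F)(F)F)c1[Si](C)(C)C | intermediate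
10 | 4,6-dibromoresorcinol | Oc1cc(O)c(Br)cc1Br | starting material
11 | 1,5-dibromo-2,4-bis(methoxymethoxy)benzene | COCOc1cc(OCOC)c(Br)cc1Br | intermediate
12 | 1-bromo-3-methylbut-2-ene | CC(C)=CCBr | starting material
13 | [5-bromo-2,4-bis(methoxymethoxy)phenyl]lithium (formed in the flask) | COCOc1cc(OCOC)c(Br)cc1[Li] | intermediate
14 | 1-bromo-2,4-bis(methoxymethoxy)-5-(3-methylbut-2-enyl)benzene | COCOc1cc(OCOC)c(CC=C(C)C)cc1Br | intermediate
15 | ethyl bromoacetate | CCOC(=O)CBr | starting material
16 | (2-ethoxy-2-oxoethyl)zinc bromide (formed in the flask) | CCOC(=O)C[Zn]Br | intermediate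
17 | ethyl 2-[2,4-bis(methoxymethoxy)-5-(3-methylbut-2-enyl)phenyl]acetate | CCOC(=O)Cc1cc(CC=C(C)C)c(OCOC)cc1OCOC | intermediate
18 | 2-[2,4-bis(methoxymethoxy)-5-(3-methylbut-2-enyl)phenyl]acetic acid | COCOc1cc(OCOC)c(CC=C(C)C)cc1CC(=O)O | intermediate
19 | 5-methoxy-3-(methoxymethoxy)benzyne (formed in the flask) | COCOC1=CC(OC)=CC#C1 | intermediate
20 | 2-caesio-5-methoxy-3-(methoxymethoxy)phenyl 2-[2,4-bis(methoxymethoxy)-5-(3-methylbut-2-enyl)phenyl]acetate (formed in the flask) | COCOc1cc(OC)cc(OC(=O)Cc2cc(CC=C(C)C)c(OCOC)cc2OCOC)c1[Cs] | intermediate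
21 | 2-[2,4-bis(methoxymethoxy)-5-(3-methylbut-2-enyl)phenyl]-1-[2-hydroxy-4-methoxy-6-(methoxymethoxy)phenyl]ethanone | COCOc1cc(OC)cc(O)c1C(=O)Cc1cc(CC=C(C)C)c(OCOC)cc1OCOC | intermediate
22 | N,N-dimethylformamide dimethyl acetal | COC(OC)N(C)C | starting material
23 | 2-[2,4-bis(methoxymethoxy)-5-(3-methylbut-2-enyl)phenyl]-3-(dimethylamino)-1-[2-hydroxy-4-methoxy-6-(methoxymethoxy)phenyl]prop-2-en-1-one (formed in the flask, alkene geometry not fixed) | COCOc1cc(OC)cc(O)c1C(=O)C(=CN(C)C)c1cc(CC=C(C)C)c(OCOC)cc1OCOC | intermediate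
24 | 3-[2,4-bis(methoxymethoxy)-5-(3-methylbut-2-enyl)phenyl]-7-methoxy-5-(methoxymethoxy)chromen-4-one | COc1cc(OCOC)c2c(=O)c(-c3cc(CC=C(C)C)c(OCOC)cc3OCOC)coc2c1 | intermediate
25 | Isopoegin B | COc1cc(O)c2c(=O)c(-c3cc(CC=C(C)C)c(O)cc3O)coc2c1 | target

**Step count**

Total: 11 steps. Longest linear sequence: 7 steps (steps 1–4 then 9–11, or equally steps 5–8 then 9–11).

**Steps most likely to fail**

Step 9. The aryl anion 20 may be protonated, or quenched by proton transfer from the acidic benzylic CH2, before the acyl shift, so that the reaction stops at the aryl ester. The aryne may also be consumed by an ene reaction with the prenyl alkene or by arylation of the product phenoxide. The fallback gives up the insertion and builds the isoflavone by cross-coupling; it sets out from bromide 14 and comes back at 24. Bromide 14 would be borylated (B2pin2, PdCl2(dppf), KOAc, dioxane, 90 °C) to 2-[2,4-bis(methoxymethoxy)-5-(3-methylbut-2-enyl)phenyl]-4,4,5,5-tetramethyl-1,3,2-dioxaborolane F1. In parallel, purchased 1-(2,6-dihydroxy-4-methoxyphenyl)ethanone F2 would be mono-protected (MOMCl, iPr2NEt, CH2Cl2; the second hydroxyl stays hydrogen-bonded to the ketone) to 1-[2-hydroxy-4-methoxy-6-(methoxymethoxy)phenyl]ethanone F3. Condensation with amide acetal 22 would give (E)-3-(dimethylamino)-1-[2-hydroxy-4-methoxy-6-(methoxymethoxy)phenyl]prop-2-en-1-one F4, and iodocyclisation (I2, pyridine, CHCl3, rt) would give 3-iodo-7-methoxy-5-(methoxymethoxy)chromen-4-one F5. Suzuki–Miyaura coupling of F1 with F5 (PdCl2(dppf), K2CO3, DME/H2O, 80 °C) should then give 24.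

Step 3. Lithiation may occur in part at the carbon between the carbamate and the OMe group, or between OMOM and OMe, giving regioisomeric silanes. The silyl triflate may also strip the MOM acetal during N-silylation, or the carbamoyl group may migrate to carbon. The fallback removes the regiochemical question by working on a symmetric substrate and adding the acetal afterwards; it sets out from diol 1 and comes back at 7. Diol 1 would be carbamoylated twice (iPrNCO, Et3N, CH2Cl2) to 5-methoxy-1,3-phenylene bis(N-isopropylcarbamate) F6. The same metalation protocol (TBSOTf 2.1 equiv, TMEDA; n-BuLi, TMEDA, −78 °C; TMSCl; aq NaHSO4) would pass through 5-methoxy-1,3-phenylene bis[N-(tert-butyldimethylsilyl)-N-isopropylcarbamate] F7, its 2-lithio derivative F8 (metalated between the two strongest directors) and the 2-trimethylsilyl bis(N-silyl) compound F9, to give 5-methoxy-2-(trimethylsilyl)-1,3-phenylene bis(N-isopropylcarbamate) F10. One carbamate would be cleaved with DBU (1.1 equiv) and Et2NH in MeCN at rt; the second should resist because it would have to expel a dianionic aryloxide. This gives 3-hydroxy-5-methoxy-2-(trimethylsilyl)phenyl N-isopropylcarbamate F11, which MOMCl and iPr2NEt in CH2Cl2 at 0 °C should convert into 7.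

Step 11. Under protic acid the liberated 4'-hydroxyl may add to the neighbouring prenyl alkene (chroman formation), or the alkene may take up HCl or methanol, while the acetals are being solvolysed. The fallback avoids having free phenols and Brønsted acid together; it sets out from 24 and comes back at 25. Treatment of 24 with TMSOTf and 2,2'-bipyridyl in CH2Cl2 at 0 °C should exchange the three aryl acetals for silyl ethers, giving 3-[2,4-bis(trimethylsilyloxy)-5-(3-methylbut-2-enyl)phenyl]-7-methoxy-5-(trimethylsilyloxy)chromen-4-one F12. Neutral hydrolysis (H2O/THF, or K2CO3/MeOH at rt) should then release 25.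

Further compounds
F1 | step 9 | 2-[2,4-bis(methoxymethoxy)-5-(3-methylbut-2-enyl)phenyl]-4,4,5,5-tetramethyl-1,3,2-dioxaborolane | COCOc1cc(OCOC)c(CC=C(C)C)cc1B1OC(C)(C)C(C)(C)O1
F2 | step 9 | 1-(2,6-dihydroxy-4-methoxyphenyl)ethanone (purchased) | CC(=O)c1c(O)cc(OC)cc1O
F3 | step 9 | 1-[2-hydroxy-4-methoxy-6-(methoxymethoxy)phenyl]ethanone | CC(=O)c1c(O)cc(OC)cc1OCOC
F4 | step 9 | (E)-3-(dimethylamino)-1-[2-hydroxy-4-methoxy-6-(methoxymethoxy)phenyl]prop-2-en-1-one | CN(C)/C=C/C(=O)c1c(O)cc(OC)cc1OCOC
F5 | step 9 | 3-iodo-7-methoxy-5-(methoxymethoxy)chromen-4-one | COCOc1cc(OC)cc2occ(I)c(=O)c12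
F6 | step 3 | 5-methoxy-1,3-phenylene bis(N-isopropylcarbamate) | COc1cc(OC(=O)NC(C)C)cc(OC(=O)NC(C)C)c1
F7 | step 3 | 5-methoxy-1,3-phenylene bis[N-(tert-butyldimethylsilyl)-N-isopropylcarbamate] | COc1cc(OC(=O)N(C(C)C)[Si](C)(C)C(C)(C)C)cc(OC(=O)N(C(C)C)[Si](C)(C)C(C)(C)C)c1
F8 | step 3 | 2-lithio-5-methoxy-1,3-phenylene bis[N-(tert-butyldimethylsilyl)-N-isopropylcarbamate] | COc1cc(OC(=O)N(C(C)C)[Si](C)(C)C(C)(C)C)c([Li])c(OC(=O)N(C(C)C)[Si](C)(C)C(C)(C)C)c1
F9 | step 3 | 5-methoxy-2-(trimethylsilyl)-1,3-phenylene bis[N-(tert-butyldimethylsilyl)-N-isopropylcarbamate] | COc1cc(OC(=O)N(C(C)C)[Si](C)(C)C(C)(C)C)c([Si](C)(C)C)c(OC(=O)N(C(C)C)[Si](C)(C)C(C)(C)C)c1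
F10 | step 3 | 5-methoxy-2-(trimethylsilyl)-1,3-phenylene bis(N-isopropylcarbamate) | COc1cc(OC(=O)NC(C)C)c([Si](C)(C)C)c(OC(=O)NC(C)C)c1
F11 | step 3 | 3-hydroxy-5-methoxy-2-(trimethylsilyl)phenyl N-isopropylcarbamate | COc1cc(O)c([Si](C)(C)C)c(OC(=O)NC(C)C)c1
F12 | step 11 | 3-[2,4-bis(trimethylsilyloxy)-5-(3-methylbut-2-enyl)phenyl]-7-methoxy-5-(trimethylsilyloxy)chromen-4-one | COc1cc(O[Si](C)(C)C)c2c(=O)c(-c3cc(CC=C(C)C)c(O[Si](C)(C)C)cc3O[Si](C)(C)C)coc2c1
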